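**Remark (assumption).** The target has no stereocentre and no configurationally stable axis: only two ortho substituents flank the ether link (OH on ring A, Br on ring B). It is therefore one achiral compound, and the "single enantiomer" demand is met without any stereo-defining step.

## Structural features

The target is a diaryl ether of two benzene rings. Ring A (C1–C6) is a phenol with OH at C1, Br at C2 and C4, and the ether oxygen at C6. Ring B (C1′–C6′) is bound through O1′ at C1′ and carries Br at C2′ and C4′. Both rings therefore show the same pattern: oxygen at position 1, bromine at positions 2 and 4. The molecule is two units of 2,4-dibromophenol less two hydrogen atoms, joined from O1′ of one unit to C6 of the other, which is the only hydrogen-bearing ortho carbon of that unit. This hidden dimer relationship is the feature the key step exploits. The four aryl C–Br bonds are fragile towards transition-metal catalysis at high temperature, metal–halogen exchange, reducing metals and UV light. The free phenol is oxidizable and, as its phenolate, can displace Br2′ intramolecularly towards a brominated dibenzo-p-dioxin under heat or light. The real difficulty is regiochemical: the ether oxygen must sit at C6 of a ring that already carries bromine at exactly C2 and C4, only one of the two adjacent oxygens may be arylated, and the bond must be made without touching four C–Br bonds.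

## Logic of the disconnections

In one sentence, the route is the oxidative dehydrodimerization of 1 through O1′-to-C6 coupling of two phenoxyl radicals.

**4 ⇒ 3.** No bond between heavy atoms is cut; the O1–H bond of 4 is exchanged for a C6–H bond, which gives the keto tautomer 3. This exposes C6 as the sp3 carbon at which the ether bond was made. The demand on the forward step is only that enolization of 3 be fast and irreversible, which the regained aromaticity of ring A ensures.

**3 ⇒ 2 + 2.** The O1′–C6 bond is cut homolytically. The cut is made here because both fragments are then the same species, 2, with every C–Br bond and both C–O bonds already in place. The gain is the largest possible: the C12 target falls to a single C6 building block, with no protecting group, no leaving group and no metal-mediated step near the C–Br bonds. The demand on the forward step is that two molecules of 2 pair oxygen to C6, rather than C6 to C6′ or at the bromine-bearing C2 and C4, and that 4 is not oxidized further.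

**2 ⇒ 1.** The O1–H hydrogen atom is restored; 2 arises from 1 by loss of one proton and one electron. The demand is a one-electron oxidant (here an anode) that does not take a second electron from 2, in a medium that keeps 1 un-ionized. 1 is a commercial commodity phenol.

## Other disconnections considered

**Alternative 1:** (the first that comes to mind) The same O1′–C6 bond is cut in the polar sense, with a protected catechol as nucleophile and a pre-activated ring B as electrophile.
- Forward key step: O-arylation of 3,5-dibromo-2-methoxyphenol A1 with bis(2,4-dibromophenyl)iodonium triflate A2 (or a copper-mediated coupling with an iodoarene) to the methyl ether A3, followed by O-demethylation to 4.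
- Ground for preferring the chosen plan: A1 and A2 are not commodity chemicals and each needs its own short synthesis. A protecting group is carried only to be removed, and one aryl group of A2 is discarded. A copper variant would have to distinguish one C–I bond from four C–Br bonds. The sequence runs to five or more steps against one and makes no use of the identical substitution pattern of the two rings.

**Alternative 2:** All four C–Br bonds are cut, leading back to 2-phenoxyphenol A4.
- Forward key step: exhaustive electrophilic bromination of A4.
- Ground for preferring the chosen plan: the first three brominations (C4 and C6 of the phenol ring, C4′ of the phenoxy ring) are directed unambiguously and should reach the tribromide A5. The fourth must enter ortho to the ether oxygen on an already deactivated bromophenoxy ring, in competition with C3 and C5 of the electron-rich phenol ring and with its oxidation. The position of the last bromine is thus not secured by the substrate, whereas in the chosen plan all four bromines are bought in place with 1.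

**Alternative 3:** Ring A is taken back to a non-aromatic six-membered ring.
- Forward sequence: opening of 2,3-epoxycyclohexanone A6 by 1 and dehydration give the 2-aryloxy enone A7.
- Forward key step: brominative aromatization of A7 (α-bromination and dehydrobromination to the phenol, then ortho and para bromination) to 4.
- Ground for preferring the chosen plan: the regiochemistry is well secured by the enone oxygen pattern. However, the plan needs three to four steps, builds ring A from a separate carbocycle, and exposes the diaryl ether to a hot HBr/Br2 medium. It uses 1 only as ring B and ignores that ring A is the same unit.

Key step: step 1

## Route

**Step 1**
Reactants: 1 2,4-dibromophenol (two molecules per molecule of product)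
Product: 4 2,4-dibromo-6-(2,4-dibromophenoxy)phenol, via 2,4-dibromophenoxyl radical 2 (not isolated), via 6-aryloxy-2,4-dibromocyclohexa-2,4-dien-1-one 3 (not isolated)
Conditions: graphite felt (+) | stainless steel (−), undivided flow cell, constant current, 0.5 F/mol of 1; Bu4NBF4, AcOH/NaOAc, MeCN–H2O 4:1, rt, N2; chromatography, unreacted 1 recycled
Reagents that add atoms: none
Why: This is an anodic oxidative phenol coupling (dehydrodimerization), the laboratory copy of the presumed biosynthetic coupling of bromophenols; anodic oxidation of ortho-brominated phenols is a known entry to ortho-hydroxy diaryl ethers, and one-electron oxidation of 2,4-dihalophenols is known to give ortho-phenoxyphenols. Proton-coupled one-electron oxidation of 1 at the carbon anode gives the neutral radical 2, whose spin sits on O1, C2, C4 and C6; two radicals 2 combine O1′ to C6 to give dienone 3, and enolization of its C6–H restores ring A and gives 4, while the cathode discharges the two protons as hydrogen. No ring is closed and no stereocenter remains, since the sp3 carbon C6 of 3 is transient and 4 is achiral. The selectivity needed is O–C6 coupling over C6–C6′ coupling and over coupling at the bromine-bearing C2 and C4. The substrate secures the second point: C6 is the only spin-bearing carbon with a hydrogen, so only adducts at C6 can be locked by enolization, whereas adducts at C2 or C4 are quinol-ether-type dienones that cannot aromatize and should dissociate back to 2. For the first point the oxygen terminus has the highest spin density and the least steric demand, and O/C6 pairing can occur in two equivalent ways against one for C6/C6′, so the ether should be favoured, although the carbon–carbon dimer is expected to accompany it. The weakly acidic, non-fluorinated medium keeps 1 un-ionized (no phenolate, hence no chain displacement of the para bromide) and leaves the radical oxygen free of strong hydrogen-bond donors, and the charge is held to half of the theoretical amount so that 1 stays in excess over the equally oxidizable 4 and is recovered.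

## Compound list

1 | 2,4-dibromophenol | Oc1ccc(Br)cc1Br | starting material
2 | 2,4-dibromophenoxyl radical (not isolated) | [O]c1ccc(Br)cc1Br | intermediate
3 | 2,4-dibromo-6-(2,4-dibromophenoxy)cyclohexa-2,4-dien-1-one (transient, racemic at C6, not isolated) | O=C1C(Br)=CC(Br)=CC1Oc1ccc(Br)cc1Br | intermediate
4 | 2,4-dibromo-6-(2,4-dibromophenoxy)phenol | Oc1c(Br)cc(Br)cc1Oc1ccc(Br)cc1Br | target

## Step count and risk

Total step count: 1. Longest linear sequence: 1 step.

The route has a single step, so there are no further steps to rank. All uncertainty lies in step 1 (the key step), and it is listed here as separate processes.

- **Competing carbon–carbon combination.** Two radicals 2 can pair C6 to C6′ instead of O1′ to C6. That adduct also bears hydrogen at the new bond and is also locked by enolization, so nothing in the substrate forbids it. It lowers the share of ether formation and requires chromatographic separation.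
- **Coupling at the bromine-bearing carbons followed by loss of bromine.** Adducts at C4 or C2 may, instead of dissociating, transfer bromine (as an electrophilic bromine donor or after cathodic reduction). This would scramble the bromination pattern of both product and starting material.
- **Over-oxidation of the product.** 4 is a phenol of similar oxidation potential to 1, so further coupling to oligomers and passivation of the anode by a polymer film are likely at high conversion. Oxidative or base- and light-induced ring closure onto C2′ towards brominated dibenzo-p-dioxins is also possible. For that reason the charge is limited, the mixture is kept cold and dark, and all fractions should be handled as potentially dioxin-containing.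
- **Second electron transfer at the anode.** Radical 2 may be oxidized to the phenoxonium ion and captured by water, giving quinone formation with loss of bromide. A low current density and a high concentration of 1 favour the bimolecular radical pairing over this path.

If anode fouling alone is the problem, the same radical 2 can be generated in solution by a peroxidase with hydrogen peroxide or by a manganese(IV) oxide; this changes conditions only and is not the fallback.

**Fallback for step 1** (known polar chemistry; sets out from 1 and returns to the route at 4). The phenoxide of 1 is arylated by nucleophilic aromatic substitution on 2-fluorobenzaldehyde (O=Cc1ccccc1F; K2CO3, DMF, 120 °C) to give 2-(2,4-dibromophenoxy)benzaldehyde F1. Baeyer–Villiger oxidation of the aldehyde (mCPBA, CH2Cl2, rt; Dakin-type aryl migration favoured by the ortho aryloxy donor) gives 2-(2,4-dibromophenoxy)phenyl formate F2. Methanolysis (cat. K2CO3, MeOH, rt) gives 2-(2,4-dibromophenoxy)phenol F3. Bromination of F3 with two equivalents of bromine (AcOH, 0 °C) should then enter only the free phenol ring, ortho and para to its OH, since the dibromophenoxy ring is deactivated, and give 4. This fallback fixes the regiochemistry by polar reactivity at the cost of four steps.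

## Further compounds

F1 | step 1 | 2-(2,4-dibromophenoxy)benzaldehyde | O=Cc1ccccc1Oc1ccc(Br)cc1Br
F2 | step 1 | 2-(2,4-dibromophenoxy)phenyl formate | O=COc1ccccc1Oc1ccc(Br)cc1Br
F3 | step 1 | 2-(2,4-dibromophenoxy)phenol | Oc1ccccc1Oc1ccc(Br)cc1Br
A1 | alternative 1 | 3,5-dibromo-2-methoxyphenol | COc1c(O)cc(Br)cc1Br
A2 | alternative 1 | bis(2,4-dibromophenyl)iodonium triflate | Brc1ccc([I+]c2ccc(Br)cc2Br)c(Br)c1.[O-]S(=O)(=O)C(F)(F)F
A3 | alternative 1 | 1,5-dibromo-3-(2,4-dibromophenoxy)-2-methoxybenzene | COc1c(Br)cc(Br)cc1Oc1ccc(Br)cc1Br
A4 | alternative 2 | 2-phenoxyphenol | Oc1ccccc1Oc1ccccc1
A5 | alternative 2 | 2,4-dibromo-6-(4-bromophenoxy)phenol | Oc1c(Br)cc(Br)cc1Oc1ccc(Br)cc1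
A6 | alternative 3 | 2,3-epoxycyclohexanone (racemic) | O=C1CCCC2OC12
A7 | alternative 3 | 2-(2,4-dibromophenoxy)cyclohex-2-en-1-one | O=C1CCCC=C1Oc1ccc(Br)cc1Br
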